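**Retrosynthetic overview**
- Target ⇐ global debenzylation of an oxolane whose only ring is closed last, by 5-exo opening of a trans-epoxide by the C5 alkoxide (forms O1–C2 with inversion; the epoxide oxygen stays as the C1′ carbinol).
- Epoxide ⇐ hydroxyl-directed epoxidation of an (E)-1,3-diarylpentenol; its styryl unit ⇐ cross-metathesis of an (E)-propenyl group with a pivaloyl-protected 4-vinylguaiacol.
- Key step: chelated glycolate Ireland–Claisen [3,3] rearrangement of a (Z)-aryl allylic ester forms C3–C4 and sets C3 (aryl) and C4 (O) together by 1,3-chirality transfer.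
- The (S,Z)-allylic alcohol ⇐ Sonogashira coupling and Lindlar reduction from (S)-but-3-yn-2-ol, the only chiral purchase; its stereocentre is consumed in the rearrangement, and C2/C1′ are then set under control of C3/C4.

Assumption: (S)-but-3-yn-2-ol is taken as an inexpensive catalogue single-enantiomer building block (the alkyne analogue of L-lactate). Locants: oxolane O1, C2 (bears C1′H(OH)Ar), C3 (Ar), C4 (OH), C5 (CH2). The target is (2S,3R,4S,1′R), with all three ring substituents cis.

**Step 1**
Reactants: 1, 1-(benzyloxy)-4-bromo-2-methoxybenzene; 2, (S)-but-3-yn-2-ol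
Product: 3, (S)-4-[4-(benzyloxy)-3-methoxyphenyl]but-3-yn-2-ol
Conditions: PdCl2(MeCN)2 (2 mol%), XPhos (6 mol%), Cs2CO3, MeCN, 70 °C
Reagents that add atoms: none (both partners are numbered reactants)
Why: Copper-free Sonogashira coupling with a bulky phosphine suited to an electron-rich aryl bromide; the carbinol stereocentre is not involved.

**Step 2**
Reactants: 3
Product: 4, (S,Z)-4-[4-(benzyloxy)-3-methoxyphenyl]but-3-en-2-ol
Conditions: H2 (1 atm), Lindlar catalyst, quinoline, EtOAc, 23 °C
Reagents that add atoms: none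
Why: Lindlar semihydrogenation adds H2 syn to give the Z-alkene; the poisoned catalyst leaves the aryl benzyl ether and the carbinol untouched.

**Step 3**
Reactants: 4; 5, 2-(benzyloxy)acetyl chloride
Product: 6, (S,Z)-4-[4-(benzyloxy)-3-methoxyphenyl]but-3-en-2-yl 2-(benzyloxy)acetate
Conditions: pyridine, DMAP (cat.), CH2Cl2, 0 °C; purify on Et3N-deactivated silica
Reagents that add atoms: none beyond reactant 5 (O=C(Cl)COCc1ccccc1)
Why: O-acylation under basic conditions retains the carbinol configuration and avoids acid, which would ionise the electron-rich allylic system.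

**Step 4**
Reactants: 6
Product: 7, (2S,3R,4E)-2-(benzyloxy)-3-[4-(benzyloxy)-3-methoxyphenyl]hex-4-enoic acid
Conditions: LiHMDS (1.5 equiv), TMSCl/Et3N, THF, −78 → 23 °C (40 °C if slow); then 1 M HCl
Reagents that add atoms: none (silyl group lost on work-up)
Why: Ireland–Claisen [3,3] rearrangement of the chelated (BnO cis to OSi) silyl ketene acetal through a chair with methyl pseudo-equatorial and the Z-aryl pseudo-axial forms C3–C4, giving the 2,3-anti (2S,3R) acid and an E-propenyl group with full chirality transfer from the (S)-carbinol.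

**Step 5**
Reactants: 7
Product: 8, (2S,3R,4E)-2-(benzyloxy)-3-[4-(benzyloxy)-3-methoxyphenyl]hex-4-en-1-ol
Conditions: LiAlH4, THF, 0 → 23 °C
Reagents that add atoms: none
Why: Hydride reduction of the carboxylic acid to the primary alcohol (future C5–OH); the carboxylate is not enolised, so C3 and C4 are untouched.

**Step 6**
Reactants: 9, 2-methoxy-4-vinylphenol
Product: 10, 2-methoxy-4-vinylphenyl pivalate
Conditions: PivCl, Et3N, DMAP (cat.), CH2Cl2, 0 °C
Reagents that add atoms: pivaloyl chloride, CC(C)(C)C(=O)Cl
Why: Phenol acylation; the pivalate makes this aryl ring electron-poor (needed for a stable benzylic epoxide in step 8) and is hindered enough to survive the alkoxide in step 9.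

**Step 7**
Reactants: 8; 10 (3 equiv)
Product: 11, (2S,3R,4E)-2-(benzyloxy)-3-[4-(benzyloxy)-3-methoxyphenyl]-5-[3-methoxy-4-(pivaloyloxy)phenyl]pent-4-en-1-ol
Conditions: Hoveyda–Grubbs II (5 mol%), 1,4-benzoquinone (10 mol%), CH2Cl2, 40 °C
Reagents that add atoms: none (10 is a numbered reactant)
Why: Olefin cross-metathesis exchanges the propenyl methyl terminus for the aryl group (propene lost) with thermodynamic E selectivity; benzoquinone suppresses Ru–H alkene migration that would destroy C3.

**Step 8**
Reactants: 11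
Product: 12, (2S,3R)-2-(benzyloxy)-3-[4-(benzyloxy)-3-methoxyphenyl]-3-{(2R,3R)-3-[3-methoxy-4-(pivaloyloxy)phenyl]oxiran-2-yl}propan-1-ol
Conditions: VO(acac)2 (5 mol%), t-BuOOH (1.5 equiv, decane), CH2Cl2, 0 → 23 °C
Reagents that add atoms: tert-butyl hydroperoxide, CC(C)(C)OO (adds the epoxide O)
Why: Hydroxyl-directed vanadium-catalysed epoxidation (Kishi-type, bishomoallylic OH): in the A(1,3)-minimised rotamer with C3–H eclipsing the alkene, the vanadate tethered through C5–O delivers oxygen to the face bearing the C4 branch, anti to the C3 aryl, giving the (2R,3R)-trans-epoxide.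

**Step 9**
Reactants: 12
Product: 13, (R)-{(2S,3R,4S)-4-(benzyloxy)-3-[4-(benzyloxy)-3-methoxyphenyl]oxolan-2-yl}(4-hydroxy-3-methoxyphenyl)methanol
Conditions: NaH (1.5 equiv), THF (0.02 M), 0 → 23 °C; then MeOH, 23 °C (NaOMe formed in situ)
Reagents that add atoms: none
Why: 5-exo-tet SN2 opening of the epoxide by the C5 alkoxide at the non-benzylic carbon inverts C2, which places the side chain cis to the C3 aryl, and leaves C1′ as the (R)-carbinol; base-only conditions and the deactivated aryl disfavour benzylic (6-endo) opening, and methanolysis then removes the pivalate once the epoxide is gone.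

**Step 10**
Reactants: 13
Product: 14, target
Conditions: H2 (1 atm), 10% Pd/C, EtOAc–MeOH, 23 °C; stop at full conversion
Reagents that add atoms: none
Why: Hydrogenolysis cleaves the three benzyl ethers (two aryl, one at C4) under neutral conditions without touching any stereocentre.

**Compound list**
1 | 1-(benzyloxy)-4-bromo-2-methoxybenzene | COc1cc(Br)ccc1OCc1ccccc1 | starting material
2 | (S)-but-3-yn-2-ol | C[C@H](O)C#C | starting material
3 | (S)-4-[4-(benzyloxy)-3-methoxyphenyl]but-3-yn-2-ol | C[C@H](O)C#Cc1ccc(OCc2ccccc2)c(OC)c1 | intermediate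
4 | (S,Z)-4-[4-(benzyloxy)-3-methoxyphenyl]but-3-en-2-ol | C[C@H](O)/C=C\c1ccc(OCc2ccccc2)c(OC)c1 | intermediate
5 | 2-(benzyloxy)acetyl chloride | O=C(Cl)COCc1ccccc1 | starting material
6 | (S,Z)-4-[4-(benzyloxy)-3-methoxyphenyl]but-3-en-2-yl 2-(benzyloxy)acetate | C[C@H](OC(=O)COCc1ccccc1)/C=C\c1ccc(OCc2ccccc2)c(OC)c1 | intermediate
7 | (2S,3R,4E)-2-(benzyloxy)-3-[4-(benzyloxy)-3-methoxyphenyl]hex-4-enoic acid | OC(=O)[C@@H](OCc1ccccc1)[C@H](/C=C/C)c1ccc(OCc2ccccc2)c(OC)c1 | intermediate
8 | (2S,3R,4E)-2-(benzyloxy)-3-[4-(benzyloxy)-3-methoxyphenyl]hex-4-en-1-ol | OC[C@@H](OCc1ccccc1)[C@H](/C=C/C)c1ccc(OCc2ccccc2)c(OC)c1 | intermediate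
9 | 2-methoxy-4-vinylphenol | C=Cc1ccc(O)c(OC)c1 | starting material
10 | 2-methoxy-4-vinylphenyl pivalate | C=Cc1ccc(OC(=O)C(C)(C)C)c(OC)c1 | intermediate
11 | (2S,3R,4E)-2-(benzyloxy)-3-[4-(benzyloxy)-3-methoxyphenyl]-5-[3-methoxy-4-(pivaloyloxy)phenyl]pent-4-en-1-ol | OC[C@@H](OCc1ccccc1)[C@H](/C=C/c1ccc(OC(=O)C(C)(C)C)c(OC)c1)c1ccc(OCc2ccccc2)c(OC)c1 | intermediate
12 | (2S,3R)-2-(benzyloxy)-3-[4-(benzyloxy)-3-methoxyphenyl]-3-{(2R,3R)-3-[3-methoxy-4-(pivaloyloxy)phenyl]oxiran-2-yl}propan-1-ol | OC[C@@H](OCc1ccccc1)[C@H]([C@H]1O[C@@H]1c1ccc(OC(=O)C(C)(C)C)c(OC)c1)c1ccc(OCc2ccccc2)c(OC)c1 | intermediate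
13 | (R)-{(2S,3R,4S)-4-(benzyloxy)-3-[4-(benzyloxy)-3-methoxyphenyl]oxolan-2-yl}(4-hydroxy-3-methoxyphenyl)methanol | COc1cc([C@H]2[C@@H]([C@H](O)c3ccc(O)c(OC)c3)OC[C@H]2OCc2ccccc2)ccc1OCc1ccccc1 | intermediate
14 | (2S,3R,4S)-2-[(R)-hydroxy(4-hydroxy-3-methoxyphenyl)methyl]-3-(4-hydroxy-3-methoxyphenyl)oxolan-4-ol | COc1cc([C@H]2[C@@H]([C@H](O)c3ccc(O)c(OC)c3)OC[C@H]2O)ccc1O | target

**Totals**
Total steps: 10. Longest linear sequence: 9 (steps 1–5, 7–10); step 6 is a one-step branch.

**Three steps most likely to fail**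
1. Step 8 (epoxidation face selectivity). The alkene is E-1,2-disubstituted, so the A(1,3) bias is modest and the directing OH is remote; the diastereomer ratio may be only moderate. Fallback: drop the epoxide and use cyclic control. Cleave the propenyl group of 8 (OsO4/NaIO4) to the γ-lactol, oxidise to the lactone, make the (Z)-benzylidene enol ether with the Petasis-type ArCH2–Ti reagent, then hydroborate–oxidise from the ring face opposite the C3/C4 substituents; this sets C2 and C1′ together and also bypasses steps 7 and 9.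
2. Step 7 (cross-metathesis). The internal alkene is α-branched and hindered, and C3–H is both benzylic and allylic, so conversion may be low or the alkene may migrate. Fallback: replace metathesis by olefination. Cleave the propenyl group of 8 to the lactol and run a Julia–Kocienski reaction with the 1-phenyltetrazolyl sulfone of the pivaloyl-protected vanillyl unit to install the E-styryl group.
3. Step 4 (Ireland–Claisen on a Z-aryl allylic glycolate). The rearrangement is slower than for E esters, may leak through a boat, and the ester is ionisation-prone. Fallback: use the well-behaved E series. Start from (R)-but-3-yn-2-ol, reduce the alkynol with Red-Al, and rearrange the PMB-glycolate; this gives the 2,3-syn acid with C3 already correct. Then invert C4 by Mitsunobu reaction on the α-hydroxy ester after DDQ removal of PMB, and reduce with LiAlH4.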